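**Retrosynthetic overview**

1. The target is a (2S)-7-hydroxy-8-prenylflavanone whose ring B is the benzo ring of a 2,2-dimethylchroman. It is reached by fluoride removal of a 7-O-triisopropylsilyl group, after an enantioselective copper hydride 1,4-reduction of the flavone C2=C3 bond has set C2.
2. The strategy rests on ring C: C4 is a single carbonyl carbon between C4a of ring A and C3, and C2–C3 together with ring B is an arylacetylene. Ring C is therefore cut at C4a–C4, C4–C3 and O1–C2 into an ortho-iodophenol, carbon monoxide and a terminal alkyne (carbonylative Sonogashira coupling with ring closure in the same flask).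
3. The iodophenol (ring A) comes from resorcinol: iodination at C4, silylation of the unhindered hydroxyl, O-allylation, Claisen rearrangement to the only open ortho carbon (the one between the two oxygens, the other being blocked by iodine), and cross-metathesis of allyl to prenyl.
4. The alkyne (ring B with its dimethylpyran ring) comes from 2,2-dimethylchroman by para-formylation and Ohira–Bestmann homologation.
5. Ring order: ring A, ring B and the dimethylchroman ring are bought in; ring C is the only ring made, in the key step.

Key step: step 8

Assumption: (S)-DTBM-SEGPHOS is taken as the ligand enantiomer that leads to the (2S)-flavanone in step 9; the sense of induction depends only on the hand of the ligand, so the (R)-ligand takes its place if a trial run shows the opposite. Prenyl means 3-methylbut-2-enyl throughout.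

**Route**

Step 1
Reactants: 1 resorcinol
Product: 2 4-iodoresorcinol (4-iodobenzene-1,3-diol)
Conditions: ICl (1.0 equiv), Et2O, 0 °C to rt
Reagents that add atoms: iodine monochloride, ClI
Why: Electrophilic aromatic iodination, in which ICl in ether should attack C4 (para to one hydroxyl, ortho to the other) and one equivalent limits twofold iodination.

Step 2
Reactants: 2 4-iodoresorcinol
Product: 3 2-iodo-5-(triisopropylsilyloxy)phenol
Conditions: TIPSCl (1.05 equiv), imidazole, CH2Cl2–DMF, 0 °C
Reagents that add atoms: triisopropylsilyl chloride, CC(C)[Si](Cl)(C(C)C)C(C)C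
Why: Silyl ether formation under steric control, since the bulky chlorosilane should take the hydroxyl para to iodine while the other hydroxyl is shielded by the neighbouring iodine atom.

Step 3
Reactants: 3 2-iodo-5-(triisopropylsilyloxy)phenol
Product: 4 allyl 2-iodo-5-(triisopropylsilyloxy)phenyl ether
Conditions: allyl bromide, K2CO3, acetone, 55 °C
Reagents that add atoms: allyl bromide, C=CCBr
Why: Williamson ether synthesis on the remaining phenol, under anhydrous carbonate conditions that an aryl triisopropylsilyl ether should survive.

Step 4
Reactants: 4 allyl 2-iodo-5-(triisopropylsilyloxy)phenyl ether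
Product: 6 2-allyl-6-iodo-3-(triisopropylsilyloxy)phenol, via ortho-dienone 5 (not isolated)
Conditions: PhNEt2 (degassed), 190 °C, sealed vessel
Reagents that add atoms: none
Why: Aromatic Claisen rearrangement, in which the [3,3] shift can deliver the allyl group only to the ortho carbon between the two oxygens because the other ortho carbon carries iodine, dienone 5 enolising to the phenol while the basic solvent suppresses acid-induced cyclisation onto the alkene.

Step 5
Reactants: 6 2-allyl-6-iodo-3-(triisopropylsilyloxy)phenol
Product: 7 6-iodo-2-prenyl-3-(triisopropylsilyloxy)phenol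
Conditions: second-generation Grubbs catalyst RuCl2(=CHPh)(PCy3)(H2IMes) (5 mol %), 2-methyl-2-butene (excess), CH2Cl2, 35 °C
Reagents that add atoms: 2-methyl-2-butene, CC=C(C)C
Why: Olefin cross-metathesis with excess 2-methyl-2-butene, the standard conversion of a terminal allyl group into prenyl with loss of propene, which tolerates the free phenol and the aryl iodide.

Step 6
Reactants: 8 2,2-dimethylchroman
Product: 10 2,2-dimethylchroman-6-carbaldehyde, via alpha-chloro ether 9 (not isolated)
Conditions: Cl2CHOMe, TiCl4, CH2Cl2, −10 to 0 °C; then ice-water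
Reagents that add atoms: dichloromethyl methyl ether, COC(Cl)Cl; water, O
Why: Rieche formylation, in which the alkoxy oxygen of the chroman directs the electrophile to the para carbon C6 and aqueous work-up hydrolyses the alpha-chloro ether 9 to the aldehyde.

Step 7
Reactants: 10 2,2-dimethylchroman-6-carbaldehyde
Product: 11 6-ethynyl-2,2-dimethylchroman
Conditions: dimethyl (1-diazo-2-oxopropyl)phosphonate, K2CO3, MeOH, 0 °C to rt
Reagents that add atoms: dimethyl (1-diazo-2-oxopropyl)phosphonate, COP(=O)(OC)C(=[N+]=[N-])C(C)=O
Why: Ohira–Bestmann (Seyferth–Gilbert) homologation, in which the diazomethylphosphonate anion released by methanolysis adds to the aldehyde and loss of phosphate and dinitrogen with 1,2-hydrogen shift gives the terminal alkyne, a sequence that works well for electron-rich aryl aldehydes.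

Step 8
Reactants: 7 6-iodo-2-prenyl-3-(triisopropylsilyloxy)phenol; 11 6-ethynyl-2,2-dimethylchroman; 12 carbon monoxide
Product: 15 2-(2,2-dimethylchroman-6-yl)-8-prenyl-7-(triisopropylsilyloxy)chromen-4-one, via ynone 13 (not isolated), via enaminone 14 (not isolated)
Conditions: PdCl2(PPh3)2 (5 mol %), CO (20 atm), Et2NH, 120 °C
Reagents that add atoms: carbon monoxide (compound 12), [C-]#[O+]; diethylamine, CCNCC (held only in intermediate 14 and released again on ring closure)
Why: Zerovalent palladium, formed from PdCl2(PPh3)2 (divalent palladium) in the amine, inserts into the C–I bond of 7, carbon monoxide inserts to give an aroylpalladium iodide, and this acylates the terminal carbon of alkyne 11 with loss of HI to diethylamine, giving ortho-hydroxyaryl ynone 13 (copper-free carbonylative Sonogashira coupling; bonds C4a–C4 and C4–C3). Diethylamine then adds to the ynone at the future C2 to give enaminone 14, and the C8a hydroxyl attacks that same carbon and expels the amine, a 6-endo addition–elimination that forms O1–C2 and closes ring C as the chromen-4-one. The closest known reaction type is the palladium-catalysed carbonylative annulation of ortho-iodophenols with terminal arylacetylenes to flavones in a secondary amine. No stereocentre is formed. The step needs CO insertion to outrun direct alkyne coupling (which would end in a 2-arylbenzofuran), secured by CO pressure and the absence of copper, and it needs 6-endo over 5-exo closure (aurone), secured by the amine relay through 14, which puts the leaving group on C2. Only the C8a hydroxyl can cyclise because O7 is silylated and para to the acyl carbon, and the prenyl group sits at C8 from the outset.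

Step 9
Reactants: 15 2-(2,2-dimethylchroman-6-yl)-8-prenyl-7-(triisopropylsilyloxy)chromen-4-one
Product: 16 (2S)-2-(2,2-dimethylchroman-6-yl)-8-prenyl-7-(triisopropylsilyloxy)chroman-4-one
Conditions: Cu(OAc)2 (5 mol %), (S)-DTBM-SEGPHOS (5.5 mol %), (EtO)2MeSiH, t-BuOH, toluene, 0 °C to rt
Reagents that add atoms: none
Why: Copper hydride asymmetric conjugate reduction of a chromone, in which the monovalent copper hydride formed from Cu(OAc)2, the bisphosphine and the silane should add hydride to C2 on the face selected by the chiral ligand and so set C2 as S, tert-butanol protonating the copper enolate at C3 before it can ring-open, while the unactivated prenyl alkene and the donor-deactivated C4 carbonyl should stay untouched.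

Step 10
Reactants: 16 (2S)-2-(2,2-dimethylchroman-6-yl)-8-prenyl-7-(triisopropylsilyloxy)chroman-4-one
Product: 17 Euchrenone a17, (2S)-2-(2,2-dimethylchroman-6-yl)-7-hydroxy-8-prenylchroman-4-one
Conditions: Bu4NF, AcOH (1:1), THF, 0 °C
Reagents that add atoms: none
Why: Fluoride-induced cleavage of the aryl silyl ether, buffered with acetic acid so that no free phenoxide or enolate builds up and the base-induced ring opening to the chalcone, which would racemise C2, should be avoided.

**Compound list**

1 | resorcinol | Oc1cccc(O)c1 | starting material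
2 | 4-iodoresorcinol | Oc1ccc(I)c(O)c1 | intermediate
3 | 2-iodo-5-(triisopropylsilyloxy)phenol | Oc1cc(O[Si](C(C)C)(C(C)C)C(C)C)ccc1I | intermediate
4 | allyl 2-iodo-5-(triisopropylsilyloxy)phenyl ether | C=CCOc1cc(O[Si](C(C)C)(C(C)C)C(C)C)ccc1I | intermediate
5 | ortho-dienone, 6-allyl-2-iodo-5-(triisopropylsilyloxy)cyclohexa-2,4-dien-1-one, racemic, not isolated | C=CCC1C(=O)C(I)=CC=C1O[Si](C(C)C)(C(C)C)C(C)C | intermediate
6 | 2-allyl-6-iodo-3-(triisopropylsilyloxy)phenol | C=CCc1c(O)c(I)ccc1O[Si](C(C)C)(C(C)C)C(C)C | intermediate
7 | 6-iodo-2-prenyl-3-(triisopropylsilyloxy)phenol | CC(C)=CCc1c(O)c(I)ccc1O[Si](C(C)C)(C(C)C)C(C)C | intermediate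
8 | 2,2-dimethylchroman | CC1(C)CCc2ccccc2O1 | starting material
9 | alpha-chloro ether, 6-[chloro(methoxy)methyl]-2,2-dimethylchroman, racemic, not isolated | COC(Cl)c1ccc2c(c1)CCC(C)(C)O2 | intermediate
10 | 2,2-dimethylchroman-6-carbaldehyde | O=Cc1ccc2c(c1)CCC(C)(C)O2 | intermediate
11 | 6-ethynyl-2,2-dimethylchroman | C#Cc1ccc2c(c1)CCC(C)(C)O2 | intermediate
12 | carbon monoxide | [C-]#[O+] | starting material
13 | ynone, 3-(2,2-dimethylchroman-6-yl)-1-[2-hydroxy-3-prenyl-4-(triisopropylsilyloxy)phenyl]prop-2-yn-1-one, not isolated | CC(C)=CCc1c(O)c(C(=O)C#Cc2ccc3c(c2)CCC(C)(C)O3)ccc1O[Si](C(C)C)(C(C)C)C(C)C | intermediate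
14 | enaminone, 3-(diethylamino)-3-(2,2-dimethylchroman-6-yl)-1-[2-hydroxy-3-prenyl-4-(triisopropylsilyloxy)phenyl]prop-2-en-1-one, alkene geometry not defined, not isolated | CCN(CC)C(=CC(=O)c1ccc(O[Si](C(C)C)(C(C)C)C(C)C)c(CC=C(C)C)c1O)c1ccc2c(c1)CCC(C)(C)O2 | intermediate
15 | 2-(2,2-dimethylchroman-6-yl)-8-prenyl-7-(triisopropylsilyloxy)chromen-4-one | CC(C)=CCc1c(O[Si](C(C)C)(C(C)C)C(C)C)ccc2c1OC(c1ccc3c(c1)CCC(C)(C)O3)=CC2=O | intermediate
16 | (2S)-2-(2,2-dimethylchroman-6-yl)-8-prenyl-7-(triisopropylsilyloxy)chroman-4-one | CC(C)=CCc1c(O[Si](C(C)C)(C(C)C)C(C)C)ccc2c1O[C@H](c1ccc3c(c1)CCC(C)(C)O3)CC2=O | intermediate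
17 | Euchrenone a17, (2S)-2-(2,2-dimethylchroman-6-yl)-7-hydroxy-8-prenylchroman-4-one | CC(C)=CCc1c(O)ccc2c1O[C@H](c1ccc3c(c1)CCC(C)(C)O3)CC2=O | target

**Step count and risks**

Total step count: 10. Longest linear sequence: 8 steps (steps 1–5, then 8–10, from resorcinol); the alkyne branch contributes steps 6 and 7.

Steps most likely to fail:

1. Step 8 (key step). Direct alkyne coupling may outrun CO insertion and end in a benzofuran; diethylamine may intercept the aroylpalladium species (aminocarbonylation); closure may go 5-exo; the amine at 120 °C may strip the silyl group. The fallback uses neither palladium nor CO gas. It sets out from 7 and 11. Alkyne 11 is deprotonated (n-BuLi, THF, −78 °C) and formylated with DMF to 3-(2,2-dimethylchroman-6-yl)prop-2-ynal F1. Iodophenol 7 is deprotonated with MeMgCl and submitted to iodine–magnesium exchange with i-PrMgCl·LiCl (THF, −20 to 0 °C) to the chloromagnesium phenoxide–arylmagnesium chloride F2, which is added to F1 to give the propargylic alcohol F3. MnO2 in CH2Cl2 oxidises F3 to ynone 13, now isolated. Et2NH in EtOH (rt to 50 °C) closes it through enaminone 14, and the route is rejoined at flavone 15.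

2. Step 9. Hydride transfer to the electron-rich vinylogous ester may be slow, facial discrimination may be poor, the enolate may ring-open and erode the enantiomeric purity, or the C4 carbonyl may be over-reduced. The fallback sets out from 15. Non-selective 1,4-reduction with LiBH(s-Bu)3 (THF, −78 °C, cold AcOH quench) gives the racemic silyl flavanone F4. Kinetic resolution follows by asymmetric transfer hydrogenation with RhCl(Cp*)[(R,R)-TsDPEN] in HCO2H–Et3N. On the usual model for TsDPEN catalysts the (2R)-enantiomer should be reduced to the cis-(2R,4R)-flavan-4-ol F5, which is separated by chromatography, while the (2S)-ketone is left behind. The route is rejoined at 16, with at most half of the material.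

3. Step 2. Regiocontrol may be lost through silylation of the iodine-flanked hydroxyl or of both hydroxyls. The fallback reverses the order of events, sets out from resorcinol 1 and replaces steps 1 and 2. Monosilylation of the symmetrical diol (TIPSCl, 1 equiv, imidazole) gives 3-(triisopropylsilyloxy)phenol F6. Iodination (I2, NaHCO3, THF–H2O, 0 °C) is then directed ortho to the free hydroxyl and para to the silyloxy group, the other activated positions being shielded by the silyl ether, as with 3-alkoxyphenols. The route is rejoined at 3.

**Further compounds**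

F1 | step 8 | 3-(2,2-dimethylchroman-6-yl)prop-2-ynal | O=CC#Cc1ccc2c(c1)CCC(C)(C)O2
F2 | step 8 | chloromagnesium 6-(chloromagnesio)-2-prenyl-3-(triisopropylsilyloxy)phenoxide | CC(C)=CCc1c(O[Mg]Cl)c([Mg]Cl)ccc1O[Si](C(C)C)(C(C)C)C(C)C
F3 | step 8 | 3-(2,2-dimethylchroman-6-yl)-1-[2-hydroxy-3-prenyl-4-(triisopropylsilyloxy)phenyl]prop-2-yn-1-ol, racemic | CC(C)=CCc1c(O)c(C(O)C#Cc2ccc3c(c2)CCC(C)(C)O3)ccc1O[Si](C(C)C)(C(C)C)C(C)C
F4 | step 9 | racemic 2-(2,2-dimethylchroman-6-yl)-8-prenyl-7-(triisopropylsilyloxy)chroman-4-one | CC(C)=CCc1c(O[Si](C(C)C)(C(C)C)C(C)C)ccc2c1OC(c1ccc3c(c1)CCC(C)(C)O3)CC2=O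
F5 | step 9 | (2R,4R)-2-(2,2-dimethylchroman-6-yl)-8-prenyl-7-(triisopropylsilyloxy)chroman-4-ol, 2,4-cis | CC(C)=CCc1c(O[Si](C(C)C)(C(C)C)C(C)C)ccc2c1O[C@@H](c1ccc3c(c1)CCC(C)(C)O3)C[C@H]2O
F6 | step 2 | 3-(triisopropylsilyloxy)phenol | Oc1cccc(O[Si](C(C)C)(C(C)C)C(C)C)c1
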